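**Retrosynthetic overview**

1. The target is (6S)-3,4-didehydro-γ,χ-carotene (carotenoid numbering: C1 = CMe2, C2 = CH2, C3=C4, C5=C18H2, C6 = stereocentre). It is cut C10 + C20 + C10: the last bond is C7=C8 (Julia–Kocienski, ring sulfone + aryl C30 polyenal), and C7'=C8' comes from a Horner–Wadsworth–Emmons reaction of a 2,3,4-trimethylbenzyl phosphonate with crocetin dialdehyde.
2. The ring is made by a formal [4+2] annulation of an acyclic dienal (C1, C6, C5, C4 with C18 and C7) with vinyltriphenylphosphonium bromide as the C2–C3 unit. A radical hydroalkylation forms C1–C2 and an intramolecular Wittig reaction forms C3=C4, in one pot.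
3. Enabling feature: in the 6,6-dimethyl-2-methylidenecyclohex-3-ene ring the quaternary gem-dimethyl carbon C1 lies next to the CH2 group C2, which is the retron of Markovnikov hydrogen atom transfer to an isopropenyl group. The cis C3=C4 bond is conjugated with the exocyclic C5=C18 bond, which is the retron of a Wittig closure on an α-methylene aldehyde.
4. C6 is set first, by rhodium-catalysed asymmetric conjugate addition of isopropenyl to a γ-silyloxy crotonate. It is never α or vinylogous to a carbonyl group under base afterwards, because the ring fragment is joined last as a sulfone.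
5. Ring order: the trimethylphenyl ring is bought; the cyclohexadiene ring is the only ring formed (step 5).

Key step: step 5

Remark: compounds 1, 2, 4, 8, 12, 15 and 19 are taken as catalogue chemicals, and the stereocentre of the target is read from the SMILES as 6S.

**Route**

Step 1
Reactants: 1 {[tert-butyl(dimethyl)silyl]oxy}acetaldehyde; 2 ethyl (triphenylphosphoranylidene)acetate
Product: 3 ethyl (2E)-4-{[tert-butyl(dimethyl)silyl]oxy}but-2-enoate
Conditions: CH2Cl2, 0 °C to rt
Reagents that add atoms: none
Why: A stabilised phosphorus ylide olefinates the unhindered aldehyde (Wittig reaction) under neutral conditions and should give the (E)-enoate.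

Step 2
Reactants: 3 ethyl (2E)-4-{[tert-butyl(dimethyl)silyl]oxy}but-2-enoate; 4 potassium trifluoro(prop-1-en-2-yl)borate
Product: 5 ethyl (3R)-3-({[tert-butyl(dimethyl)silyl]oxy}methyl)-4-methylpent-4-enoate
Conditions: [Rh(cod)2]BF4 (3 mol%), (S)-BINAP (3.3 mol%), toluene/H2O 10:1, 100 °C
Reagents that add atoms: none
Why: Rhodium-catalysed asymmetric 1,4-addition of an alkenylboron reagent to an enoate (Hayashi–Miyaura reaction); the (S)-BINAP–rhodium isopropenyl species should add to the α-si face of the (E)-enoate, which sets the future C6 centre as 3R, and water protonates the rhodium enolate.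

Step 3
Reactants: 5 ethyl (3R)-3-({[tert-butyl(dimethyl)silyl]oxy}methyl)-4-methylpent-4-enoate
Product: 6 (3R)-3-({[tert-butyl(dimethyl)silyl]oxy}methyl)-4-methylpent-4-enal
Conditions: i-Bu2AlH (1.1 equiv), CH2Cl2, −78 °C; aq. potassium sodium tartrate
Reagents that add atoms: none
Why: Partial reduction of the ester with i-Bu2AlH at −78 °C stops at the aluminium hemiacetal, which gives the aldehyde on work-up; the stereocentre is β to the carbonyl group and cannot epimerise by enolisation.

Step 4
Reactants: 6 (3R)-3-({[tert-butyl(dimethyl)silyl]oxy}methyl)-4-methylpent-4-enal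
Product: 7 (3S)-3-({[tert-butyl(dimethyl)silyl]oxy}methyl)-4-methyl-2-methylidenepent-4-enal
Conditions: 37% aq. CH2O, pyrrolidine (10 mol%), EtCO2H (10 mol%), i-PrOH, 45 °C
Reagents that add atoms: formaldehyde, C=O
Why: Organocatalytic α-methylenation (Mannich condensation of the enamine with the iminium ion of formaldehyde, then loss of pyrrolidine) installs C18 on C5 without touching the adjacent stereocentre.

Step 5
Reactants: 7 (3S)-3-({[tert-butyl(dimethyl)silyl]oxy}methyl)-4-methyl-2-methylidenepent-4-enal; 8 ethenyl(triphenyl)phosphonium bromide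
Product: 10 tert-butyl{[(1S)-6,6-dimethyl-2-methylidenecyclohex-3-en-1-yl]methoxy}dimethylsilane, via phosphonium salt 9 (not isolated)
Conditions: Fe(acac)3 (0.5 equiv), PhSiH3 (2 equiv), 8 (1.5 equiv), EtOH, 60 °C, slow addition of 7; then evaporation, THF, KOt-Bu (1.6 equiv), 0 °C to rt
Reagents that add atoms: none
Why: Proposed new method: a trivalent iron hydride made from Fe(acac)3, PhSiH3 and ethanol should transfer a hydrogen atom to the CH2 terminus of the isopropenyl group (Mukaiyama-type hydrogen atom transfer), the tertiary C1 radical should add to the β-carbon of the cationic vinylphosphonium salt 8 (C1–C2 bond, quaternary centre), and divalent iron should reduce the electron-poor α-phosphonio radical to the ylide, which ethanol buffers as salt 9 and which KOt-Bu regenerates for an intramolecular Wittig reaction with the aldehyde (C3=C4 bond). The closest known reaction types are the iron-hydride Giese-type hydroalkylation of 1,1-disubstituted alkenes with electron-poor alkenes, the photocatalytic addition of alkyl radicals to vinylphosphonium salts followed by Wittig olefination, and the polar Schweizer annulation with the same reagent. The six-membered ring closes by 6-exo-trig attack of the ylide carbon on the aldehyde C=O and collapse of the fused oxaphosphetane, so the ring alkene can only be cis. No stereocentre is created: C6 is neither a radical site nor acidic under these conditions and is carried through unchanged. The step needs hydrogen atom transfer to the isopropenyl group and not to the enal (iron hydrides prefer electron-rich 1,1-dialkyl alkenes over acceptor alkenes, the basis of the Giese cross-coupling), capture of the nucleophilic radical by 8 and not by the enal of a second molecule (8 is cationic, more electrophilic and in excess, 7 is added slowly, and intramolecular attack on the enal would need a four-membered ring), and 1,2- and not 1,4-addition of the non-stabilised ylide to the enal (the normal preference, here through a six-membered closure).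

Step 6
Reactants: 10 tert-butyl{[(1S)-6,6-dimethyl-2-methylidenecyclohex-3-en-1-yl]methoxy}dimethylsilane
Product: 11 [(1S)-6,6-dimethyl-2-methylidenecyclohex-3-en-1-yl]methanol
Conditions: n-Bu4NF (1.2 equiv), THF, 0 °C to rt
Reagents that add atoms: none
Why: Fluoride cleaves the primary silyl ether (desilylation); neither the diene nor the C6–H bond reacts with n-Bu4NF.

Step 7
Reactants: 11 [(1S)-6,6-dimethyl-2-methylidenecyclohex-3-en-1-yl]methanol; 12 1-phenyl-1H-tetrazole-5-thiol
Product: 13 5-({[(1S)-6,6-dimethyl-2-methylidenecyclohex-3-en-1-yl]methyl}sulfanyl)-1-phenyl-1H-tetrazole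
Conditions: PPh3, DIAD, THF, 0 °C to rt
Reagents that add atoms: none
Why: Mitsunobu thioetherification: the acidic heteroaryl thiol displaces the activated primary oxyphosphonium group by SN2 at the CH2 group, so C6 is not involved.

Step 8
Reactants: 13 5-({[(1S)-6,6-dimethyl-2-methylidenecyclohex-3-en-1-yl]methyl}sulfanyl)-1-phenyl-1H-tetrazole
Product: 14 5-({[(1S)-6,6-dimethyl-2-methylidenecyclohex-3-en-1-yl]methyl}sulfonyl)-1-phenyl-1H-tetrazole
Conditions: (NH4)6Mo7O24·4H2O (10 mol%), 30% aq. H2O2 (4 equiv), EtOH, 0 °C to rt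
Reagents that add atoms: hydrogen peroxide, OO
Why: Molybdate-catalysed peroxide oxidation of a thioether to the sulfone is far faster than epoxidation of an unactivated diene, so the ring diene should survive at 0 °C with limited H2O2.

Step 9
Reactants: 15 2,3,4-trimethylbenzaldehyde
Product: 16 (2,3,4-trimethylphenyl)methanol
Conditions: NaBH4, MeOH, 0 °C
Reagents that add atoms: none
Why: Borohydride reduction of an aryl aldehyde to the benzylic alcohol.

Step 10
Reactants: 16 (2,3,4-trimethylphenyl)methanol
Product: 17 1-(bromomethyl)-2,3,4-trimethylbenzene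
Conditions: PBr3 (0.4 equiv), Et2O, 0 °C
Reagents that add atoms: phosphorus tribromide, BrP(Br)Br
Why: PBr3 converts the benzylic alcohol into the bromide by SN2 displacement of the phosphite ester.

Step 11
Reactants: 17 1-(bromomethyl)-2,3,4-trimethylbenzene
Product: 18 diethyl [(2,3,4-trimethylphenyl)methyl]phosphonate
Conditions: P(OEt)3 (neat), 140 °C
Reagents that add atoms: triethyl phosphite, CCOP(OCC)OCC
Why: Michaelis–Arbuzov reaction of a benzylic bromide with triethyl phosphite.

Step 12
Reactants: 18 diethyl [(2,3,4-trimethylphenyl)methyl]phosphonate; 19 crocetin dialdehyde, (2E,4E,6E,8E,10E,12E,14E)-2,6,11,15-tetramethylhexadeca-2,4,6,8,10,12,14-heptaenedial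
Product: 20 (2E,4E,6E,8E,10E,12E,14E,16E)-2,6,11,15-tetramethyl-17-(2,3,4-trimethylphenyl)heptadeca-2,4,6,8,10,12,14,16-octaenal
Conditions: KOt-Bu, THF, 0 °C; slow addition to 19 (2.5 equiv), THF, 0 °C to rt, dark
Reagents that add atoms: none
Why: Horner–Wadsworth–Emmons olefination of the benzylic phosphonate anion, added slowly to an excess of the symmetrical dialdehyde, should give the mono-adduct with an (E)-C7'=C8' bond and leave the other aldehyde for the last step.

Step 13
Reactants: 14 5-({[(1S)-6,6-dimethyl-2-methylidenecyclohex-3-en-1-yl]methyl}sulfonyl)-1-phenyl-1H-tetrazole; 20 (2E,4E,6E,8E,10E,12E,14E,16E)-2,6,11,15-tetramethyl-17-(2,3,4-trimethylphenyl)heptadeca-2,4,6,8,10,12,14,16-octaenal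
Product: 21 (6S)-3,4-didehydro-γ,χ-carotene (CNP0344069.1), all-E
Conditions: KN(SiMe3)2 (0.95 equiv per 14), DME/THF, −60 °C; then 20 in THF, −60 °C to rt, dark, argon
Reagents that add atoms: none
Why: Julia–Kocienski olefination: the metalated 1-phenyltetrazolyl sulfone adds to the aldehyde, and Smiles rearrangement with loss of SO2 and tetrazololate should give the (E)-C7=C8 alkene; C6 is β to the carbanion, the product has no carbonyl group, and the base is used in deficit, so the configuration should be retained.

**Compound list**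

1 | {[tert-butyl(dimethyl)silyl]oxy}acetaldehyde | CC(C)(C)[Si](C)(C)OCC=O | starting material
2 | ethyl (triphenylphosphoranylidene)acetate | CCOC(=O)C=P(c1ccccc1)(c1ccccc1)c1ccccc1 | starting material
3 | ethyl (2E)-4-{[tert-butyl(dimethyl)silyl]oxy}but-2-enoate | CCOC(=O)/C=C/CO[Si](C)(C)C(C)(C)C | intermediate
4 | potassium trifluoro(prop-1-en-2-yl)borate | [K+].C=C(C)[B-](F)(F)F | starting material
5 | ethyl (3R)-3-({[tert-butyl(dimethyl)silyl]oxy}methyl)-4-methylpent-4-enoate | C=C(C)[C@@H](CC(=O)OCC)CO[Si](C)(C)C(C)(C)C | intermediate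
6 | (3R)-3-({[tert-butyl(dimethyl)silyl]oxy}methyl)-4-methylpent-4-enal | C=C(C)[C@@H](CC=O)CO[Si](C)(C)C(C)(C)C | intermediate
7 | (3S)-3-({[tert-butyl(dimethyl)silyl]oxy}methyl)-4-methyl-2-methylidenepent-4-enal | C=C(C)[C@@H](C(=C)C=O)CO[Si](C)(C)C(C)(C)C | intermediate
8 | ethenyl(triphenyl)phosphonium bromide | C=C[P+](c1ccccc1)(c1ccccc1)c1ccccc1.[Br-] | starting material
9 | [(4S)-4-({[tert-butyl(dimethyl)silyl]oxy}methyl)-5-formyl-3,3-dimethylhex-5-en-1-yl](triphenyl)phosphonium bromide | CC(C)(CC[P+](c1ccccc1)(c1ccccc1)c1ccccc1)[C@@H](C(=C)C=O)CO[Si](C)(C)C(C)(C)C.[Br-] | intermediate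
10 | tert-butyl{[(1S)-6,6-dimethyl-2-methylidenecyclohex-3-en-1-yl]methoxy}dimethylsilane | C=C1C=CCC(C)(C)[C@@H]1CO[Si](C)(C)C(C)(C)C | intermediate
11 | [(1S)-6,6-dimethyl-2-methylidenecyclohex-3-en-1-yl]methanol | C=C1C=CCC(C)(C)[C@@H]1CO | intermediate
12 | 1-phenyl-1H-tetrazole-5-thiol | Sc1nnnn1-c1ccccc1 | starting material
13 | 5-({[(1S)-6,6-dimethyl-2-methylidenecyclohex-3-en-1-yl]methyl}sulfanyl)-1-phenyl-1H-tetrazole | C=C1C=CCC(C)(C)[C@@H]1CSc1nnnn1-c1ccccc1 | intermediate
14 | 5-({[(1S)-6,6-dimethyl-2-methylidenecyclohex-3-en-1-yl]methyl}sulfonyl)-1-phenyl-1H-tetrazole | C=C1C=CCC(C)(C)[C@@H]1CS(=O)(=O)c1nnnn1-c1ccccc1 | intermediate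
15 | 2,3,4-trimethylbenzaldehyde | O=Cc1ccc(C)c(C)c1C | starting material
16 | (2,3,4-trimethylphenyl)methanol | OCc1ccc(C)c(C)c1C | intermediate
17 | 1-(bromomethyl)-2,3,4-trimethylbenzene | BrCc1ccc(C)c(C)c1C | intermediate
18 | diethyl [(2,3,4-trimethylphenyl)methyl]phosphonate | CCOP(=O)(Cc1ccc(C)c(C)c1C)OCC | intermediate
19 | crocetin dialdehyde, (2E,4E,6E,8E,10E,12E,14E)-2,6,11,15-tetramethylhexadeca-2,4,6,8,10,12,14-heptaenedial | O=C/C(C)=C/C=C/C(C)=C/C=C/C=C(C)/C=C/C=C(C)/C=O | starting material
20 | (2E,4E,6E,8E,10E,12E,14E,16E)-2,6,11,15-tetramethyl-17-(2,3,4-trimethylphenyl)heptadeca-2,4,6,8,10,12,14,16-octaenal | O=C/C(C)=C/C=C/C(C)=C/C=C/C=C(C)/C=C/C=C(C)/C=C/c1ccc(C)c(C)c1C | intermediate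
21 | (6S)-3,4-didehydro-γ,χ-carotene (CNP0344069.1) | C=C1C=CCC(C)(C)[C@@H]1/C=C/C(C)=C/C=C/C(C)=C/C=C/C=C(C)/C=C/C=C(C)/C=C/c1ccc(C)c(C)c1C | target

**Step count and risks**

Total step count: 13. Longest linear sequence: 9 steps (steps 1 to 8, then step 13).

Steps most likely to fail:

Step 5 (proposed method). What may go wrong: capture of the tertiary radical by the enal of another molecule in place of 8 (oligomerisation), failure of the α-phosphonio radical to be reduced so that iron does not turn over, or interception of the aldehyde by the ylide that base forms from unconsumed 8. The fallback uses known reactions only and moves the radical step ahead of the enal. It sets out from ester 5. Iron-hydride hydroalkylation with phenyl vinyl sulfone (Fe(acac)3, PhSiH3, EtOH, 60 °C) should give ethyl (3R)-3-({[tert-butyl(dimethyl)silyl]oxy}methyl)-4,4-dimethyl-6-(phenylsulfonyl)hexanoate F1. Reduction with i-Bu2AlH at −78 °C should give (3R)-3-({[tert-butyl(dimethyl)silyl]oxy}methyl)-4,4-dimethyl-6-(phenylsulfonyl)hexanal F2, and methylenation as in step 4 should give (3S)-3-({[tert-butyl(dimethyl)silyl]oxy}methyl)-4,4-dimethyl-2-methylidene-6-(phenylsulfonyl)hexanal F3. LiN(i-Pr)2 (THF, −78 °C) should close the ring by addition of the sulfonyl carbanion to the aldehyde, and Ac2O should trap the alkoxide as (3S)-3-({[tert-butyl(dimethyl)silyl]oxy}methyl)-4,4-dimethyl-2-methylidene-6-(phenylsulfonyl)cyclohexyl acetate F4. Reductive elimination with SmI2 (THF/DMPU, Julia–Lythgoe olefination) rejoins the route at 10.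

Step 13. What may go wrong: slow or reversible addition of the hindered sulfonyl carbanion to the vinylogous aldehyde, incomplete (E)-selectivity in the Smiles–elimination sequence, or base-mediated loss of the C6 configuration in the product. The fallback sets out from alcohol 11. I2, PPh3 and imidazole (CH2Cl2, 0 °C) should give (4S)-4-(iodomethyl)-5,5-dimethyl-3-methylidenecyclohex-1-ene F5, and PBu3 (MeCN, 60 °C) should give tributyl{[(1S)-6,6-dimethyl-2-methylidenecyclohex-3-en-1-yl]methyl}phosphonium iodide F6. Its ylide (NaN(SiMe3)2, THF, −78 °C) is condensed with 20; trialkylphosphonium ylides are known to favour (E)-alkenes with conjugated aldehydes. This Wittig route rejoins the main route at 21 and also by-passes the sulfur oxidation of step 8.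

Step 2. What may go wrong: slow insertion of the ester acceptor relative to protodeboronation of 4 at 100 °C, and erosion of enantioselectivity. The fallback is an auxiliary-controlled conjugate addition and sets out from aldehyde 1. Masamune–Roush olefination (LiCl, i-Pr2NEt, MeCN) with (4S)-3-[(diethoxyphosphoryl)acetyl]-4-phenyl-1,3-oxazolidin-2-one should give (4S)-3-[(2E)-4-{[tert-butyl(dimethyl)silyl]oxy}but-2-enoyl]-4-phenyl-1,3-oxazolidin-2-one F7. Isopropenylmagnesium bromide with CuBr·SMe2 (THF, −78 to −20 °C) should add anti to the phenyl group of the chelated imide and give (4S)-3-[(3R)-3-({[tert-butyl(dimethyl)silyl]oxy}methyl)-4-methylpent-4-enoyl]-4-phenyl-1,3-oxazolidin-2-one F8. LiBH4 (THF/H2O) should remove the auxiliary and give (3R)-3-({[tert-butyl(dimethyl)silyl]oxy}methyl)-4-methylpent-4-en-1-ol F9, and Dess–Martin oxidation rejoins the route at 6.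

**Further compounds**

F1 | step 5 | ethyl (3R)-3-({[tert-butyl(dimethyl)silyl]oxy}methyl)-4,4-dimethyl-6-(phenylsulfonyl)hexanoate | CC(C)(CCS(=O)(=O)c1ccccc1)[C@@H](CC(=O)OCC)CO[Si](C)(C)C(C)(C)C
F2 | step 5 | (3R)-3-({[tert-butyl(dimethyl)silyl]oxy}methyl)-4,4-dimethyl-6-(phenylsulfonyl)hexanal | CC(C)(CCS(=O)(=O)c1ccccc1)[C@@H](CC=O)CO[Si](C)(C)C(C)(C)C
F3 | step 5 | (3S)-3-({[tert-butyl(dimethyl)silyl]oxy}methyl)-4,4-dimethyl-2-methylidene-6-(phenylsulfonyl)hexanal | CC(C)(CCS(=O)(=O)c1ccccc1)[C@@H](C(=C)C=O)CO[Si](C)(C)C(C)(C)C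
F4 | step 5 | (3S)-3-({[tert-butyl(dimethyl)silyl]oxy}methyl)-4,4-dimethyl-2-methylidene-6-(phenylsulfonyl)cyclohexyl acetate | C=C1C(OC(C)=O)C(S(=O)(=O)c2ccccc2)CC(C)(C)[C@@H]1CO[Si](C)(C)C(C)(C)C
F5 | step 13 | (4S)-4-(iodomethyl)-5,5-dimethyl-3-methylidenecyclohex-1-ene | C=C1C=CCC(C)(C)[C@@H]1CI
F6 | step 13 | tributyl{[(1S)-6,6-dimethyl-2-methylidenecyclohex-3-en-1-yl]methyl}phosphonium iodide | C=C1C=CCC(C)(C)[C@@H]1C[P+](CCCC)(CCCC)CCCC.[I-]
F7 | step 2 | (4S)-3-[(2E)-4-{[tert-butyl(dimethyl)silyl]oxy}but-2-enoyl]-4-phenyl-1,3-oxazolidin-2-one | CC(C)(C)[Si](C)(C)OC/C=C/C(=O)N1C(=O)OC[C@@H]1c1ccccc1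
F8 | step 2 | (4S)-3-[(3R)-3-({[tert-butyl(dimethyl)silyl]oxy}methyl)-4-methylpent-4-enoyl]-4-phenyl-1,3-oxazolidin-2-one | C=C(C)[C@@H](CC(=O)N1C(=O)OC[C@@H]1c1ccccc1)CO[Si](C)(C)C(C)(C)C
F9 | step 2 | (3R)-3-({[tert-butyl(dimethyl)silyl]oxy}methyl)-4-methylpent-4-en-1-ol | C=C(C)[C@@H](CCO)CO[Si](C)(C)C(C)(C)C
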